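The route rests on cutting ring A, the anisole ring, at C1–C6 and C2–C3. Its C3–C6 segment (H at C3 and C5, Br at C4 and C6) is the diene of 3,5-dibromo-2-pyrone, and C1 and C2, the two oxygen-bearing carbons, come from an alkyne. One Diels–Alder/CO2-extrusion operation between the pyrone and an ynol-ether alkynylboronate builds ring A with all four substituents in place: the alkyne carbon already bonded to the ring B oxygen becomes C1, and the boron-bearing carbon becomes C2, later the methoxy-bearing carbon. The precursor is a pinacol alkynylboronate whose alkyne carries the benzyl-protected 4,6-dibromo ring B as an aryloxy group.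

Key step: step 5

Remark on numbering: in ring A, C1 bears the aryloxy oxygen, C2 the methoxy group and C4/C6 bromine; in ring B, C1' bears the ether oxygen, C2' the hydroxyl and C4'/C6' bromine.

Step 1
Reactants: 1 2-(benzyloxy)phenol
Product: 3 2-(benzyloxy)-4,6-dibromophenol, via 2-(benzyloxy)-4-bromophenol 2 (not isolated)
Conditions: NBS (2.05 equiv), MeCN, 0 °C → rt
Reagents that add atoms: N-bromosuccinimide, O=C1CCC(=O)N1Br
Why: Electrophilic aromatic bromination is governed by the free hydroxyl, the strongest donor on the ring, which sends the first bromine para to itself (giving 2) and the second to its only free ortho position, while the positions activated solely by the benzyloxy group stay untouched.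

Step 2
Reactants: 3 2-(benzyloxy)-4,6-dibromophenol; 4 trichloroethylene (1.5 equiv)
Product: 6 1-(benzyloxy)-3,5-dibromo-2-{[(E)-1,2-dichloroethenyl]oxy}benzene, via dichloroacetylene 5 (not isolated)
Conditions: K2CO3 (2 equiv), DMF, 70 °C
Reagents that add atoms: none
Why: Base-mediated O-dichlorovinylation of a phenol: K2CO3 strips HCl from 4 to give dichloroacetylene 5, and anti addition of the phenoxide across it delivers the (E)-dichlorovinyl ether under conditions that leave aryl bromides and the benzyl ether alone.

Step 3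
Reactants: 6 1-(benzyloxy)-3,5-dibromo-2-{[(E)-1,2-dichloroethenyl]oxy}benzene
Product: 10 2-{[2-(benzyloxy)-4,6-dibromophenoxy]ethynyl}-4,4,5,5-tetramethyl-1,3,2-dioxaborolane, via chloroalkyne 7 (not isolated), via lithium acetylide 8 (not isolated), via lithium borate 9 (not isolated)
Conditions: PhLi (2.05 equiv), THF, −78 → −40 °C; i-PrOBpin (1.1 equiv), −78 °C; HCl (2 M in Et2O, 1.05 equiv), −78 °C → rt
Reagents that add atoms: 2-isopropoxy-4,4,5,5-tetramethyl-1,3,2-dioxaborolane (i-PrOBpin), CC(C)OB1OC(C)(C)C(C)(C)O1
Why: The established dichlorovinyl ether route to metalated ynol ethers (elimination to chloroalkyne 7, chlorine–lithium exchange at the sp carbon to acetylide 8) is coupled to the standard alkynylboronate synthesis (borate 9, released by one equivalent of anhydrous HCl); PhLi is used in place of an alkyllithium because aryllithium/aryl bromide exchange is slow at −78 °C while vinylic deprotonation and exchange at the alkynyl chloride are fast.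

Step 4
Reactants: 11 coumalic acid (2-oxo-2H-pyran-5-carboxylic acid)
Product: 13 3,5-dibromo-2H-pyran-2-one, via 5-bromo-2H-pyran-2-one 12 (not isolated)
Conditions: NBS (2.5 equiv), LiOAc, MeCN/H2O, rt
Reagents that add atoms: N-bromosuccinimide, O=C1CCC(=O)N1Br
Why: Halodecarboxylation of the Hunsdiecker type replaces the C5 carboxylate by bromine (giving 12), and electrophilic bromination at C3, the other nucleophilic carbon of the pyrone, completes a one-flask conversion documented for coumalic acid itself.

Step 5
Reactants: 10 2-{[2-(benzyloxy)-4,6-dibromophenoxy]ethynyl}-4,4,5,5-tetramethyl-1,3,2-dioxaborolane; 13 3,5-dibromo-2H-pyran-2-one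
Product: 15 2-{2-[2-(benzyloxy)-4,6-dibromophenoxy]-3,5-dibromophenyl}-4,4,5,5-tetramethyl-1,3,2-dioxaborolane, via bridged lactone 14 (not isolated)
Conditions: 10 (1.3 equiv), toluene, 130 °C, sealed tube
Reagents that add atoms: none
Why: The electron-poor diene of 13 (C3=C4–C5=C6) and the oxygen-polarised alkyne of 10 should combine in a thermal inverse-demand [4+2] cycloaddition to bridged lactone 14, which expels CO2 by retro-[4+2] reaction at the same temperature and aromatises. The closest known reaction types are the benzannulation of 2-pyrones with alkynylboronic esters to arylboronic esters and that of 2-pyrones with ynol ethers or ynamines to aryl ethers or anilines. Ring A is closed as a six-membered carbocycle by intermolecular (4+2) annulation, both new σ-bonds (C1–C6 and C2–C3 of ring A) arising in the cycloaddition. No stereocentre survives, since the two bridgehead centres of 14 are erased when CO2 leaves. The one selectivity needed is regiochemical: oxygen donation makes the boron-bearing alkyne carbon the nucleophilic terminus, which bonds to the electrophilic C6 of the pyrone, so the oxygen-bearing carbon joins the brominated C3 and the bulky boronate ends up beside C–H and away from bromine. The aryl bromides and the benzyl ether are inert under these neutral thermal conditions.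

Step 6
Reactants: 15 2-{2-[2-(benzyloxy)-4,6-dibromophenoxy]-3,5-dibromophenyl}-4,4,5,5-tetramethyl-1,3,2-dioxaborolane
Product: 16 2-[2-(benzyloxy)-4,6-dibromophenoxy]-3,5-dibromophenol
Conditions: 30% aq H2O2, 1 M aq NaOH, THF, 0 °C → rt
Reagents that add atoms: hydrogen peroxide, OO
Why: Oxidation of an arylboronic ester with basic hydrogen peroxide (hydroperoxide adds to boron, the aryl group shifts from boron to oxygen, the borate ester hydrolyses) is fast at 0 °C and does not touch aryl bromides, the diaryl ether or the benzyl ether.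

Step 7
Reactants: 16 2-[2-(benzyloxy)-4,6-dibromophenoxy]-3,5-dibromophenol
Product: 17 1-(benzyloxy)-3,5-dibromo-2-(2,4-dibromo-6-methoxyphenoxy)benzene
Conditions: MeI, K2CO3, DMF, rt
Reagents that add atoms: iodomethane, CI
Why: Williamson etherification of the only free phenol in 16, the ring B oxygen still being capped by benzyl, places the methyl group unambiguously on ring A.

Step 8
Reactants: 17 1-(benzyloxy)-3,5-dibromo-2-(2,4-dibromo-6-methoxyphenoxy)benzene
Product: 18 3,5-dibromo-2-(2,4-dibromo-6-methoxyphenoxy)phenol (target)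
Conditions: BCl3 (1 M in CH2Cl2), C6HMe5, CH2Cl2, −78 °C; then MeOH/H2O
Reagents that add atoms: none
Why: Lewis acid debenzylation with BCl3 and pentamethylbenzene as cation scavenger cleaves aryl benzyl ethers at −78 °C, a temperature at which the aryl methyl ether, the diaryl ether and the C–Br bonds should be inert, so only the ring B hydroxyl is set free.

Compound list
1 | 2-(benzyloxy)phenol | Oc1ccccc1OCc1ccccc1 | starting material
2 | 2-(benzyloxy)-4-bromophenol | Oc1ccc(Br)cc1OCc1ccccc1 | intermediate (not isolated)
3 | 2-(benzyloxy)-4,6-dibromophenol | Oc1c(OCc2ccccc2)cc(Br)cc1Br | intermediate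
4 | trichloroethylene | ClC=C(Cl)Cl | starting material
5 | dichloroacetylene | ClC#CCl | intermediate (not isolated)
6 | 1-(benzyloxy)-3,5-dibromo-2-{[(E)-1,2-dichloroethenyl]oxy}benzene | Cl/C=C(/Cl)Oc1c(OCc2ccccc2)cc(Br)cc1Br | intermediate
7 | 1-(benzyloxy)-3,5-dibromo-2-[(chloroethynyl)oxy]benzene | ClC#COc1c(OCc2ccccc2)cc(Br)cc1Br | intermediate (not isolated)
8 | lithium 2-[2-(benzyloxy)-4,6-dibromophenoxy]ethynide | [Li]C#COc1c(OCc2ccccc2)cc(Br)cc1Br | intermediate (not isolated)
9 | lithium {[2-(benzyloxy)-4,6-dibromophenoxy]ethynyl}(isopropoxy)(pinacolato)borate | [Li+].CC(C)O[B-]1(C#COc2c(OCc3ccccc3)cc(Br)cc2Br)OC(C)(C)C(C)(C)O1 | intermediate (not isolated)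
10 | 2-{[2-(benzyloxy)-4,6-dibromophenoxy]ethynyl}-4,4,5,5-tetramethyl-1,3,2-dioxaborolane | CC1(C)OB(C#COc2c(OCc3ccccc3)cc(Br)cc2Br)OC1(C)C | intermediate
11 | coumalic acid (2-oxo-2H-pyran-5-carboxylic acid) | O=C(O)C1=COC(=O)C=C1 | starting material
12 | 5-bromo-2H-pyran-2-one | O=C1OC=C(Br)C=C1 | intermediate (not isolated)
13 | 3,5-dibromo-2H-pyran-2-one | O=C1OC=C(Br)C=C1Br | intermediate
14 | 5-[2-(benzyloxy)-4,6-dibromophenoxy]-4,7-dibromo-6-(4,4,5,5-tetramethyl-1,3,2-dioxaborolan-2-yl)-2-oxabicyclo[2.2.2]octa-5,7-dien-3-one (racemic, one enantiomer drawn; the two bridgeheads are fixed relative to each other by the bicycle) | O=C1O[C@@H]2C(Br)=C[C@@]1(Br)C(Oc3c(OCc4ccccc4)cc(Br)cc3Br)=C2B5OC(C)(C)C(C)(C)O5 | intermediate (not isolated)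
15 | 2-{2-[2-(benzyloxy)-4,6-dibromophenoxy]-3,5-dibromophenyl}-4,4,5,5-tetramethyl-1,3,2-dioxaborolane | CC1(C)OB(c2cc(Br)cc(Br)c2Oc2c(OCc3ccccc3)cc(Br)cc2Br)OC1(C)C | intermediate
16 | 2-[2-(benzyloxy)-4,6-dibromophenoxy]-3,5-dibromophenol | Oc1cc(Br)cc(Br)c1Oc1c(OCc2ccccc2)cc(Br)cc1Br | intermediate
17 | 1-(benzyloxy)-3,5-dibromo-2-(2,4-dibromo-6-methoxyphenoxy)benzene | COc1cc(Br)cc(Br)c1Oc1c(OCc2ccccc2)cc(Br)cc1Br | intermediate
18 | 3,5-dibromo-2-(2,4-dibromo-6-methoxyphenoxy)phenol | COc1cc(Br)cc(Br)c1Oc1c(O)cc(Br)cc1Br | target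

Total step count: 8. Longest linear sequence: 7 (steps 1, 2, 3, 5, 6, 7, 8); step 4 is a one-step side branch.

Steps most likely to fail

Step 5. The cycloaddition may be slower than thermal decay of the ynol ether boronate, or the alkyne may add in the reverse orientation. The fallback abandons ring construction for a substitution and sets out from 3. SNAr of 3 with commercial 3,5-dibromo-2-fluorobenzaldehyde (Cs2CO3, DMAc, 100 °C) should give 2-[2-(benzyloxy)-4,6-dibromophenoxy]-3,5-dibromobenzaldehyde F1. Baeyer–Villiger oxidation (mCPBA, CH2Cl2), favoured by the ortho aryloxy donor, should give 2-[2-(benzyloxy)-4,6-dibromophenoxy]-3,5-dibromophenyl formate F2. Methanolysis (K2CO3, MeOH) returns to the route at 16.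

Step 3. Bromine–lithium exchange on ring B may compete with the exchange at the alkynyl chloride, and boron may be lost by hydrolysis while 10 is isolated. The fallback sets out from 3, bypasses step 2 as well, and needs no halogen–metal exchange.
- Transfer vinylation (vinyl acetate, [Ir(cod)Cl]2, Na2CO3, toluene, 100 °C) should give 1-(benzyloxy)-3,5-dibromo-2-(ethenyloxy)benzene F3.
- Bromine addition (Br2, CH2Cl2, −78 °C) gives 1-(benzyloxy)-3,5-dibromo-2-(1,2-dibromoethoxy)benzene F4.
- i-Pr2NEt removes the first HBr to give 1-(benzyloxy)-3,5-dibromo-2-[(2-bromoethenyl)oxy]benzene F5.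
- KOC(CH3)3 in THF removes the second to give 1-(benzyloxy)-3,5-dibromo-2-(ethynyloxy)benzene F6.
- LiN(SiMe3)2 (THF, −78 °C) deprotonates only the alkyne C–H, and the route is rejoined at lithium acetylide 8, which is borylated as in step 3. Compound 10 would then be carried crude into step 5.

Step 8. The Lewis acid, held between the two neighbouring ring A oxygens, may also cleave the methyl ether, or the benzyl cation may alkylate an arene. The fallback sets out from 16 and removes benzyl before any methyl ether exists. BCl3/C6HMe5 (CH2Cl2, −78 °C) should give the symmetrical 2,2'-oxybis(3,5-dibromophenol) F7, whose two hydroxyls are equivalent. Methylation with one equivalent of MeI (K2CO3, acetone) then reaches 18 by statistical monoalkylation, with unreacted F7 recycled.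

Further compounds
F1 | step 5 | 2-[2-(benzyloxy)-4,6-dibromophenoxy]-3,5-dibromobenzaldehyde | O=Cc1cc(Br)cc(Br)c1Oc1c(OCc2ccccc2)cc(Br)cc1Br
F2 | step 5 | 2-[2-(benzyloxy)-4,6-dibromophenoxy]-3,5-dibromophenyl formate | O=COc1cc(Br)cc(Br)c1Oc1c(OCc2ccccc2)cc(Br)cc1Br
F3 | step 3 | 1-(benzyloxy)-3,5-dibromo-2-(ethenyloxy)benzene | C=COc1c(OCc2ccccc2)cc(Br)cc1Br
F4 | step 3 | 1-(benzyloxy)-3,5-dibromo-2-(1,2-dibromoethoxy)benzene (racemic) | BrCC(Br)Oc1c(OCc2ccccc2)cc(Br)cc1Br
F5 | step 3 | 1-(benzyloxy)-3,5-dibromo-2-[(2-bromoethenyl)oxy]benzene (E/Z mixture) | BrC=COc1c(OCc2ccccc2)cc(Br)cc1Br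
F6 | step 3 | 1-(benzyloxy)-3,5-dibromo-2-(ethynyloxy)benzene | C#COc1c(OCc2ccccc2)cc(Br)cc1Br
F7 | step 8 | 2,2'-oxybis(3,5-dibromophenol) | Oc1cc(Br)cc(Br)c1Oc1c(O)cc(Br)cc1Br
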